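## Retrosynthetic overview

1. Rings are lettered A–H from the 2,4,6‑trihydroxyphenoxy end (A) to the 3,4,5‑trihydroxyphenoxy end (H). All hydroxyls outside ring A are carried as benzyl ethers and released in one final hydrogenolysis.
2. Ring A is built de novo and last: 2‑aryloxyphloroglucinol ⇒ methyl 6‑aryloxy‑3,5‑dioxohexanoate (ring closure by intramolecular Claisen) ⇒ heptamer aryloxyacetate + methyl acetoacetate dianion (intermolecular Claisen condensation, the key C–C bond).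
3. Rings B–H come from seven aryl‑ether disconnections, each made by Cu‑catalysed coupling of the growing phenol with a bromobenzaldehyde, followed by Dakin oxidation of CHO to the next phenol.
4. Order: H (from gallaldehyde) → G → F → E → D → C → B as preformed arenes, using 2‑bromo‑3,4,5‑tris(benzyloxy)benzaldehyde for G, E, C and 4‑bromo‑3,5‑bis(benzyloxy)benzaldehyde for F, D, B; then ring A is constructed.

Assumption: the target has no stereocentre or other stereo‑element, so it is made as the single achiral compound drawn; no step creates a stereocentre.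

## Route

Step 1
Reactants: 1 3,4,5-trihydroxybenzaldehyde
Product: 2 3,4,5-tris(benzyloxy)benzaldehyde
Conditions: BnBr (3.3 equiv), K2CO3, DMF, 60 °C, N2
Reagents that add atoms: benzyl bromide BrCc1ccccc1
Why: Williamson ether synthesis on three acidic phenols is routine and leaves the aldehyde untouched.

Step 2
Reactants: 2 3,4,5-tris(benzyloxy)benzaldehyde
Product: 3 2-bromo-3,4,5-tris(benzyloxy)benzaldehyde
Conditions: NBS (1.05 equiv), MeCN, rt, dark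
Reagents that add atoms: N-bromosuccinimide O=C1CCC(=O)N1Br
Why: Electrophilic aromatic bromination can only occur at the two equivalent free ring positions, which are activated ortho/para by benzyloxy groups, and the first bromine deactivates the ring against a second.

Step 3
Reactants: 4 4-bromo-3,5-dihydroxybenzoic acid
Product: 5 benzyl 4-bromo-3,5-bis(benzyloxy)benzoate
Conditions: BnBr (3.5 equiv), K2CO3, DMF, 60 °C
Reagents that add atoms: benzyl bromide BrCc1ccccc1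
Why: Exhaustive Williamson alkylation converts both phenols and the carboxylate in one operation.

Step 4
Reactants: 5 benzyl 4-bromo-3,5-bis(benzyloxy)benzoate
Product: 6 [4-bromo-3,5-bis(benzyloxy)phenyl]methanol
Conditions: DIBAL-H (2.5 equiv), CH2Cl2, −78 → 0 °C; Rochelle salt
Reagents that add atoms: none
Why: Hydride reduction of the ester to the benzylic alcohol leaves the aryl bromide and benzyl ethers intact at low temperature.

Step 5
Reactants: 6 [4-bromo-3,5-bis(benzyloxy)phenyl]methanol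
Product: 7 4-bromo-3,5-bis(benzyloxy)benzaldehyde
Conditions: MnO2 (10 equiv), CH2Cl2, rt
Reagents that add atoms: none
Why: MnO2 oxidises benzylic alcohols selectively to aldehydes without over‑oxidation.

Step 6
Reactants: 2 3,4,5-tris(benzyloxy)benzaldehyde
Product: 9 3,4,5-tris(benzyloxy)phenol, via 3,4,5-tris(benzyloxy)phenyl formate 8 (not isolated)
Conditions: mCPBA (1.3 equiv), CH2Cl2, 0 °C → rt; then K2CO3 (cat.), MeOH, rt
Reagents that add atoms: meta-chloroperoxybenzoic acid OOC(=O)c1cccc(Cl)c1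
Why: In this Dakin‑type Baeyer–Villiger oxidation the electron‑rich aryl group migrates in preference to hydrogen, and the formate is methanolysed to the phenol.

Step 7
Reactants: 9 3,4,5-tris(benzyloxy)phenol; 3 2-bromo-3,4,5-tris(benzyloxy)benzaldehyde
Product: 10 G–H dimer aldehyde 3,4,5-tris(benzyloxy)-2-[3,4,5-tris(benzyloxy)phenoxy]benzaldehyde
Conditions: CuI (10 mol%), N,N-dimethylglycine·HCl (30 mol%), Cs2CO3, dioxane, 100 °C, Ar
Reagents that add atoms: none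
Why: Ullmann‑type Cu‑catalysed C–O coupling of an unhindered phenoxide with an aryl bromide activated by its ortho formyl group.

Step 8
Reactants: 10 G–H dimer aldehyde
Product: 12 G–H dimer phenol 3,4,5-tris(benzyloxy)-2-[3,4,5-tris(benzyloxy)phenoxy]phenol, via G–H dimer formate 11 (not isolated)
Conditions: mCPBA (1.3 equiv), NaHCO3, CH2Cl2, 0 °C → rt; then K2CO3 (cat.), MeOH, rt
Reagents that add atoms: meta-chloroperoxybenzoic acid OOC(=O)c1cccc(Cl)c1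
Why: Dakin‑type Baeyer–Villiger oxidation; the ring carries ortho aryloxy and para benzyloxy donors, so aryl migration is favoured.

Step 9
Reactants: 12 G–H dimer phenol; 7 4-bromo-3,5-bis(benzyloxy)benzaldehyde
Product: 13 F–G–H trimer aldehyde [3,5-bis(benzyloxy)-4-(aryloxy)benzaldehyde; aryloxy = 12 less its phenolic H]
Conditions: CuI (20 mol%), picolinic acid (40 mol%), K3PO4, DMSO, 100 °C, Ar
Reagents that add atoms: none
Why: Ullmann‑type C–O coupling at a bromide activated by the para formyl group, with a ligand system suited to ortho‑substituted partners.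

Step 10
Reactants: 13 F–G–H trimer aldehyde
Product: 15 F–G–H trimer phenol [3,5-bis(benzyloxy)-4-(aryloxy)phenol; aryloxy = 12 less its phenolic H], via F–G–H trimer formate 14 (not isolated)
Conditions: mCPBA (1.3 equiv), NaHCO3, CH2Cl2, 0 °C → rt; then K2CO3 (cat.), MeOH, rt
Reagents that add atoms: meta-chloroperoxybenzoic acid OOC(=O)c1cccc(Cl)c1
Why: Dakin‑type Baeyer–Villiger oxidation of a para‑aryloxy benzaldehyde, the same reactivity as 3,4,5‑trialkoxybenzaldehydes.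

Step 11
Reactants: 15 F–G–H trimer phenol; 3 2-bromo-3,4,5-tris(benzyloxy)benzaldehyde
Product: 16 E–H tetramer aldehyde [3,4,5-tris(benzyloxy)-2-(aryloxy)benzaldehyde; aryloxy = 15 less its phenolic H]
Conditions: CuI (10 mol%), N,N-dimethylglycine·HCl (30 mol%), Cs2CO3, dioxane, 100 °C, Ar
Reagents that add atoms: none
Why: Ullmann‑type C–O coupling as in step 7; the phenol oxygen is flanked by two ring hydrogens and the bromide is ortho‑formyl activated.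

Step 12
Reactants: 16 E–H tetramer aldehyde
Product: 18 E–H tetramer phenol [3,4,5-tris(benzyloxy)-2-(aryloxy)phenol; aryloxy = 15 less its phenolic H], via E–H tetramer formate 17 (not isolated)
Conditions: mCPBA (1.3 equiv), NaHCO3, CH2Cl2, 0 °C → rt; then K2CO3 (cat.), MeOH, rt
Reagents that add atoms: meta-chloroperoxybenzoic acid OOC(=O)c1cccc(Cl)c1
Why: Dakin‑type Baeyer–Villiger oxidation as in step 8.

Step 13
Reactants: 18 E–H tetramer phenol; 7 4-bromo-3,5-bis(benzyloxy)benzaldehyde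
Product: 19 D–H pentamer aldehyde [3,5-bis(benzyloxy)-4-(aryloxy)benzaldehyde; aryloxy = 18 less its phenolic H]
Conditions: CuI (20 mol%), picolinic acid (40 mol%), K3PO4, DMSO, 100 °C, Ar
Reagents that add atoms: none
Why: Ullmann‑type C–O coupling as in step 9, with the para formyl group activating the flanked bromide.

Step 14
Reactants: 19 D–H pentamer aldehyde
Product: 21 D–H pentamer phenol [3,5-bis(benzyloxy)-4-(aryloxy)phenol; aryloxy = 18 less its phenolic H], via D–H pentamer formate 20 (not isolated)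
Conditions: mCPBA (1.3 equiv), NaHCO3, CH2Cl2, 0 °C → rt; then K2CO3 (cat.), MeOH, rt
Reagents that add atoms: meta-chloroperoxybenzoic acid OOC(=O)c1cccc(Cl)c1
Why: Dakin‑type Baeyer–Villiger oxidation as in step 10.

Step 15
Reactants: 21 D–H pentamer phenol; 3 2-bromo-3,4,5-tris(benzyloxy)benzaldehyde
Product: 22 C–H hexamer aldehyde [3,4,5-tris(benzyloxy)-2-(aryloxy)benzaldehyde; aryloxy = 21 less its phenolic H]
Conditions: CuI (10 mol%), N,N-dimethylglycine·HCl (30 mol%), Cs2CO3, dioxane, 100 °C, Ar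
Reagents that add atoms: none
Why: Ullmann‑type C–O coupling as in steps 7 and 11.

Step 16
Reactants: 22 C–H hexamer aldehyde
Product: 24 C–H hexamer phenol [3,4,5-tris(benzyloxy)-2-(aryloxy)phenol; aryloxy = 21 less its phenolic H], via C–H hexamer formate 23 (not isolated)
Conditions: mCPBA (1.3 equiv), NaHCO3, CH2Cl2, 0 °C → rt; then K2CO3 (cat.), MeOH, rt
Reagents that add atoms: meta-chloroperoxybenzoic acid OOC(=O)c1cccc(Cl)c1
Why: Dakin‑type Baeyer–Villiger oxidation as in step 8.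

Step 17
Reactants: 24 C–H hexamer phenol; 7 4-bromo-3,5-bis(benzyloxy)benzaldehyde
Product: 25 B–H heptamer aldehyde [3,5-bis(benzyloxy)-4-(aryloxy)benzaldehyde; aryloxy = 24 less its phenolic H]
Conditions: CuI (20 mol%), picolinic acid (40 mol%), K3PO4, DMSO, 100 °C, Ar
Reagents that add atoms: none
Why: Ullmann‑type C–O coupling as in steps 9 and 13.

Step 18
Reactants: 25 B–H heptamer aldehyde
Product: 27 B–H heptamer phenol [3,5-bis(benzyloxy)-4-(aryloxy)phenol; aryloxy = 24 less its phenolic H], via B–H heptamer formate 26 (not isolated)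
Conditions: mCPBA (1.3 equiv), NaHCO3, CH2Cl2, 0 °C → rt; then K2CO3 (cat.), MeOH, rt
Reagents that add atoms: meta-chloroperoxybenzoic acid OOC(=O)c1cccc(Cl)c1
Why: Dakin‑type Baeyer–Villiger oxidation as in step 10, giving the unhindered phenol on ring B.

Step 19
Reactants: 27 B–H heptamer phenol; 28 methyl bromoacetate
Product: 29 heptamer aryloxyacetate [methyl 2-(aryloxy)acetate; aryloxy = 27 less its phenolic H]
Conditions: K2CO3, acetone, 50 °C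
Reagents that add atoms: none
Why: Williamson O‑alkylation of an unhindered phenoxide with a primary α‑halo ester is fast and clean.

Step 20
Reactants: 29 heptamer aryloxyacetate; 30 methyl acetoacetate
Product: 32 heptamer diketo ester [methyl 6-(aryloxy)-3,5-dioxohexanoate; aryloxy = 27 less its phenolic H], via methyl acetoacetate dianion 31 (not isolated)
Conditions: 30 (3 equiv), LDA (6 equiv), THF, 0 °C; then 29, −78 → 0 °C; 1 M HCl
Reagents that add atoms: none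
Why: In this crossed Claisen condensation the γ‑carbanion of the acetoacetate dianion acylates the electrophilic α‑aryloxy ester, and excess dianion absorbs the acidic proton of the product.

Step 21
Reactants: 32 heptamer diketo ester
Product: 33 octadeca-O-benzyl target [2-(aryloxy)benzene-1,3,5-triol; aryloxy = 27 less its phenolic H]
Conditions: NaOMe (5 equiv), MeOH/THF 1:1, 100 °C (sealed), Ar; then 1 M HCl, 0 °C
Reagents that add atoms: none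
Why: Intramolecular Claisen (Dieckmann‑type) cyclisation of the C6 carbanion, acidified by the ketone and the aryloxy group, onto the C1 ester gives the cyclohexanetrione, and its tautomerisation to the phloroglucinol makes C‑acylation irreversible while O‑acylation to the pyrone is reversed by methoxide.

Step 22
Reactants: 33 octadeca-O-benzyl target
Product: 34 CNP0206369.0
Conditions: H2 (1 atm), 20% Pd(OH)2/C, THF/MeOH 1:1, rt; filter and concentrate under Ar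
Reagents that add atoms: none
Why: Catalytic hydrogenolysis cleaves all eighteen benzyl aryl ethers under neutral conditions that leave the diaryl ethers and aromatic rings untouched.

## Compound list

1 | 3,4,5-trihydroxybenzaldehyde | O=Cc1cc(O)c(O)c(O)c1 | starting material
2 | 3,4,5-tris(benzyloxy)benzaldehyde | O=Cc1cc(OCc9ccccc9)c(OCc9ccccc9)c(OCc9ccccc9)c1 | intermediate
3 | 2-bromo-3,4,5-tris(benzyloxy)benzaldehyde | O=Cc1cc(OCc9ccccc9)c(OCc9ccccc9)c(OCc9ccccc9)c1Br | intermediate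
4 | 4-bromo-3,5-dihydroxybenzoic acid | OC(=O)c1cc(O)c(Br)c(O)c1 | starting material
5 | benzyl 4-bromo-3,5-bis(benzyloxy)benzoate | O=C(OCc9ccccc9)c1cc(OCc9ccccc9)c(Br)c(OCc9ccccc9)c1 | intermediate
6 | [4-bromo-3,5-bis(benzyloxy)phenyl]methanol | OCc1cc(OCc9ccccc9)c(Br)c(OCc9ccccc9)c1 | intermediate
7 | 4-bromo-3,5-bis(benzyloxy)benzaldehyde | O=Cc1cc(OCc9ccccc9)c(Br)c(OCc9ccccc9)c1 | intermediate
8 | 3,4,5-tris(benzyloxy)phenyl formate | O=COc1cc(OCc9ccccc9)c(OCc9ccccc9)c(OCc9ccccc9)c1 | intermediate (not isolated)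
9 | 3,4,5-tris(benzyloxy)phenol (ring H) | Oc1cc(OCc9ccccc9)c(OCc9ccccc9)c(OCc9ccccc9)c1 | intermediate
10 | G–H dimer aldehyde: 3,4,5-tris(benzyloxy)-2-[3,4,5-tris(benzyloxy)phenoxy]benzaldehyde | O=Cc1cc(OCc9ccccc9)c(OCc9ccccc9)c(OCc9ccccc9)c1Oc1cc(OCc9ccccc9)c(OCc9ccccc9)c(OCc9ccccc9)c1 | intermediate
11 | G–H dimer formate: 3,4,5-tris(benzyloxy)-2-[3,4,5-tris(benzyloxy)phenoxy]phenyl formate | O=COc1cc(OCc9ccccc9)c(OCc9ccccc9)c(OCc9ccccc9)c1Oc1cc(OCc9ccccc9)c(OCc9ccccc9)c(OCc9ccccc9)c1 | intermediate (not isolated)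
12 | G–H dimer phenol: 3,4,5-tris(benzyloxy)-2-[3,4,5-tris(benzyloxy)phenoxy]phenol | Oc1cc(OCc9ccccc9)c(OCc9ccccc9)c(OCc9ccccc9)c1Oc1cc(OCc9ccccc9)c(OCc9ccccc9)c(OCc9ccccc9)c1 | intermediate
13 | F–G–H trimer aldehyde: 3,5-bis(benzyloxy)-4-(aryloxy)benzaldehyde, aryloxy = 12 less its phenolic H | O=Cc4cc(OCc9ccccc9)c(Oc5cc(OCc9ccccc9)c(OCc9ccccc9)c(OCc9ccccc9)c5Oc5cc(OCc9ccccc9)c(OCc9ccccc9)c(OCc9ccccc9)c5)c(OCc9ccccc9)c4 | intermediate
14 | F–G–H trimer formate: formate ester of 15 | O=COc4cc(OCc9ccccc9)c(Oc5cc(OCc9ccccc9)c(OCc9ccccc9)c(OCc9ccccc9)c5Oc5cc(OCc9ccccc9)c(OCc9ccccc9)c(OCc9ccccc9)c5)c(OCc9ccccc9)c4 | intermediate (not isolated)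
15 | F–G–H trimer phenol: 3,5-bis(benzyloxy)-4-(aryloxy)phenol, aryloxy = 12 less its phenolic H | Oc4cc(OCc9ccccc9)c(Oc5cc(OCc9ccccc9)c(OCc9ccccc9)c(OCc9ccccc9)c5Oc5cc(OCc9ccccc9)c(OCc9ccccc9)c(OCc9ccccc9)c5)c(OCc9ccccc9)c4 | intermediate
16 | E–H tetramer aldehyde: 3,4,5-tris(benzyloxy)-2-(aryloxy)benzaldehyde, aryloxy = 15 less its phenolic H | O=Cc4cc(OCc9ccccc9)c(OCc9ccccc9)c(OCc9ccccc9)c4Oc4cc(OCc9ccccc9)c(Oc5cc(OCc9ccccc9)c(OCc9ccccc9)c(OCc9ccccc9)c5Oc5cc(OCc9ccccc9)c(OCc9ccccc9)c(OCc9ccccc9)c5)c(OCc9ccccc9)c4 | intermediate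
17 | E–H tetramer formate: formate ester of 18 | O=COc4cc(OCc9ccccc9)c(OCc9ccccc9)c(OCc9ccccc9)c4Oc4cc(OCc9ccccc9)c(Oc5cc(OCc9ccccc9)c(OCc9ccccc9)c(OCc9ccccc9)c5Oc5cc(OCc9ccccc9)c(OCc9ccccc9)c(OCc9ccccc9)c5)c(OCc9ccccc9)c4 | intermediate (not isolated)
18 | E–H tetramer phenol: 3,4,5-tris(benzyloxy)-2-(aryloxy)phenol, aryloxy = 15 less its phenolic H | Oc4cc(OCc9ccccc9)c(OCc9ccccc9)c(OCc9ccccc9)c4Oc4cc(OCc9ccccc9)c(Oc5cc(OCc9ccccc9)c(OCc9ccccc9)c(OCc9ccccc9)c5Oc5cc(OCc9ccccc9)c(OCc9ccccc9)c(OCc9ccccc9)c5)c(OCc9ccccc9)c4 | intermediate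
19 | D–H pentamer aldehyde: 3,5-bis(benzyloxy)-4-(aryloxy)benzaldehyde, aryloxy = 18 less its phenolic H | O=Cc3cc(OCc9ccccc9)c(Oc4cc(OCc9ccccc9)c(OCc9ccccc9)c(OCc9ccccc9)c4Oc4cc(OCc9ccccc9)c(Oc5cc(OCc9ccccc9)c(OCc9ccccc9)c(OCc9ccccc9)c5Oc5cc(OCc9ccccc9)c(OCc9ccccc9)c(OCc9ccccc9)c5)c(OCc9ccccc9)c4)c(OCc9ccccc9)c3 | intermediate
20 | D–H pentamer formate: formate ester of 21 | O=COc3cc(OCc9ccccc9)c(Oc4cc(OCc9ccccc9)c(OCc9ccccc9)c(OCc9ccccc9)c4Oc4cc(OCc9ccccc9)c(Oc5cc(OCc9ccccc9)c(OCc9ccccc9)c(OCc9ccccc9)c5Oc5cc(OCc9ccccc9)c(OCc9ccccc9)c(OCc9ccccc9)c5)c(OCc9ccccc9)c4)c(OCc9ccccc9)c3 | intermediate (not isolated)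
21 | D–H pentamer phenol: 3,5-bis(benzyloxy)-4-(aryloxy)phenol, aryloxy = 18 less its phenolic H | Oc3cc(OCc9ccccc9)c(Oc4cc(OCc9ccccc9)c(OCc9ccccc9)c(OCc9ccccc9)c4Oc4cc(OCc9ccccc9)c(Oc5cc(OCc9ccccc9)c(OCc9ccccc9)c(OCc9ccccc9)c5Oc5cc(OCc9ccccc9)c(OCc9ccccc9)c(OCc9ccccc9)c5)c(OCc9ccccc9)c4)c(OCc9ccccc9)c3 | intermediate
22 | C–H hexamer aldehyde: 3,4,5-tris(benzyloxy)-2-(aryloxy)benzaldehyde, aryloxy = 21 less its phenolic H | O=Cc3cc(OCc9ccccc9)c(OCc9ccccc9)c(OCc9ccccc9)c3Oc3cc(OCc9ccccc9)c(Oc4cc(OCc9ccccc9)c(OCc9ccccc9)c(OCc9ccccc9)c4Oc4cc(OCc9ccccc9)c(Oc5cc(OCc9ccccc9)c(OCc9ccccc9)c(OCc9ccccc9)c5Oc5cc(OCc9ccccc9)c(OCc9ccccc9)c(OCc9ccccc9)c5)c(OCc9ccccc9)c4)c(OCc9ccccc9)c3 | intermediate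
23 | C–H hexamer formate: formate ester of 24 | O=COc3cc(OCc9ccccc9)c(OCc9ccccc9)c(OCc9ccccc9)c3Oc3cc(OCc9ccccc9)c(Oc4cc(OCc9ccccc9)c(OCc9ccccc9)c(OCc9ccccc9)c4Oc4cc(OCc9ccccc9)c(Oc5cc(OCc9ccccc9)c(OCc9ccccc9)c(OCc9ccccc9)c5Oc5cc(OCc9ccccc9)c(OCc9ccccc9)c(OCc9ccccc9)c5)c(OCc9ccccc9)c4)c(OCc9ccccc9)c3 | intermediate (not isolated)
24 | C–H hexamer phenol: 3,4,5-tris(benzyloxy)-2-(aryloxy)phenol, aryloxy = 21 less its phenolic H | Oc3cc(OCc9ccccc9)c(OCc9ccccc9)c(OCc9ccccc9)c3Oc3cc(OCc9ccccc9)c(Oc4cc(OCc9ccccc9)c(OCc9ccccc9)c(OCc9ccccc9)c4Oc4cc(OCc9ccccc9)c(Oc5cc(OCc9ccccc9)c(OCc9ccccc9)c(OCc9ccccc9)c5Oc5cc(OCc9ccccc9)c(OCc9ccccc9)c(OCc9ccccc9)c5)c(OCc9ccccc9)c4)c(OCc9ccccc9)c3 | intermediate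
25 | B–H heptamer aldehyde: 3,5-bis(benzyloxy)-4-(aryloxy)benzaldehyde, aryloxy = 24 less its phenolic H | O=Cc2cc(OCc9ccccc9)c(Oc3cc(OCc9ccccc9)c(OCc9ccccc9)c(OCc9ccccc9)c3Oc3cc(OCc9ccccc9)c(Oc4cc(OCc9ccccc9)c(OCc9ccccc9)c(OCc9ccccc9)c4Oc4cc(OCc9ccccc9)c(Oc5cc(OCc9ccccc9)c(OCc9ccccc9)c(OCc9ccccc9)c5Oc5cc(OCc9ccccc9)c(OCc9ccccc9)c(OCc9ccccc9)c5)c(OCc9ccccc9)c4)c(OCc9ccccc9)c3)c(OCc9ccccc9)c2 | intermediate
26 | B–H heptamer formate: formate ester of 27 | O=COc2cc(OCc9ccccc9)c(Oc3cc(OCc9ccccc9)c(OCc9ccccc9)c(OCc9ccccc9)c3Oc3cc(OCc9ccccc9)c(Oc4cc(OCc9ccccc9)c(OCc9ccccc9)c(OCc9ccccc9)c4Oc4cc(OCc9ccccc9)c(Oc5cc(OCc9ccccc9)c(OCc9ccccc9)c(OCc9ccccc9)c5Oc5cc(OCc9ccccc9)c(OCc9ccccc9)c(OCc9ccccc9)c5)c(OCc9ccccc9)c4)c(OCc9ccccc9)c3)c(OCc9ccccc9)c2 | intermediate (not isolated)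
27 | B–H heptamer phenol: 3,5-bis(benzyloxy)-4-(aryloxy)phenol, aryloxy = 24 less its phenolic H | Oc2cc(OCc9ccccc9)c(Oc3cc(OCc9ccccc9)c(OCc9ccccc9)c(OCc9ccccc9)c3Oc3cc(OCc9ccccc9)c(Oc4cc(OCc9ccccc9)c(OCc9ccccc9)c(OCc9ccccc9)c4Oc4cc(OCc9ccccc9)c(Oc5cc(OCc9ccccc9)c(OCc9ccccc9)c(OCc9ccccc9)c5Oc5cc(OCc9ccccc9)c(OCc9ccccc9)c(OCc9ccccc9)c5)c(OCc9ccccc9)c4)c(OCc9ccccc9)c3)c(OCc9ccccc9)c2 | intermediate
28 | methyl bromoacetate | COC(=O)CBr | starting material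
29 | heptamer aryloxyacetate: methyl 2-(aryloxy)acetate, aryloxy = 27 less its phenolic H | COC(=O)COc2cc(OCc9ccccc9)c(Oc3cc(OCc9ccccc9)c(OCc9ccccc9)c(OCc9ccccc9)c3Oc3cc(OCc9ccccc9)c(Oc4cc(OCc9ccccc9)c(OCc9ccccc9)c(OCc9ccccc9)c4Oc4cc(OCc9ccccc9)c(Oc5cc(OCc9ccccc9)c(OCc9ccccc9)c(OCc9ccccc9)c5Oc5cc(OCc9ccccc9)c(OCc9ccccc9)c(OCc9ccccc9)c5)c(OCc9ccccc9)c4)c(OCc9ccccc9)c3)c(OCc9ccccc9)c2 | intermediate
30 | methyl acetoacetate | COC(=O)CC(C)=O | starting material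
31 | dilithium dianion of methyl acetoacetate (C2 and C4 deprotonated) | [Li+].[Li+].[CH2-]C(=O)[CH-]C(=O)OC | intermediate (not isolated)
32 | heptamer diketo ester: methyl 6-(aryloxy)-3,5-dioxohexanoate, aryloxy = 27 less its phenolic H | COC(=O)CC(=O)CC(=O)COc2cc(OCc9ccccc9)c(Oc3cc(OCc9ccccc9)c(OCc9ccccc9)c(OCc9ccccc9)c3Oc3cc(OCc9ccccc9)c(Oc4cc(OCc9ccccc9)c(OCc9ccccc9)c(OCc9ccccc9)c4Oc4cc(OCc9ccccc9)c(Oc5cc(OCc9ccccc9)c(OCc9ccccc9)c(OCc9ccccc9)c5Oc5cc(OCc9ccccc9)c(OCc9ccccc9)c(OCc9ccccc9)c5)c(OCc9ccccc9)c4)c(OCc9ccccc9)c3)c(OCc9ccccc9)c2 | intermediate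
33 | octadeca-O-benzyl target: 2-(aryloxy)benzene-1,3,5-triol, aryloxy = 27 less its phenolic H (ring A free, rings B–H benzylated) | Oc1cc(O)c(Oc2cc(OCc9ccccc9)c(Oc3cc(OCc9ccccc9)c(OCc9ccccc9)c(OCc9ccccc9)c3Oc3cc(OCc9ccccc9)c(Oc4cc(OCc9ccccc9)c(OCc9ccccc9)c(OCc9ccccc9)c4Oc4cc(OCc9ccccc9)c(Oc5cc(OCc9ccccc9)c(OCc9ccccc9)c(OCc9ccccc9)c5Oc5cc(OCc9ccccc9)c(OCc9ccccc9)c(OCc9ccccc9)c5)c(OCc9ccccc9)c4)c(OCc9ccccc9)c3)c(OCc9ccccc9)c2)c(O)c1 | intermediate
34 | CNP0206369.0 (octameric phlorotannin, achiral) | Oc1cc(O)c(Oc2cc(O)c(Oc3cc(O)c(O)c(O)c3Oc3cc(O)c(Oc4cc(O)c(O)c(O)c4Oc4cc(O)c(Oc5cc(O)c(O)c(O)c5Oc5cc(O)c(O)c(O)c5)c(O)c4)c(O)c3)c(O)c2)c(O)c1 | target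

## Step count and risks

Total steps: 22. Longest linear sequence: 18 (steps 1, 6 and 7–22).

Most likely to fail, first: step 9 (and its repeats, steps 13 and 17). The bromide of 7 sits between two benzyloxy groups and the phenol carries an ortho aryloxy group, so the copper coupling may stall. The fallback replaces the cross‑coupling by an uncatalysed addition–elimination on a fluoride. It sets out from 7, which is acetalised with ethylene glycol (TsOH, toluene, Dean–Stark) to 2-[4-bromo-3,5-bis(benzyloxy)phenyl]-1,3-dioxolane F1. Bromine–lithium exchange (n‑BuLi, THF, −78 °C) and quench with N‑fluorobenzenesulfonimide give 2-[4-fluoro-3,5-bis(benzyloxy)phenyl]-1,3-dioxolane F2. Aqueous HCl in THF releases 4-fluoro-3,5-bis(benzyloxy)benzaldehyde F3. F3 reacts with phenol 12 (Cs2CO3, DMSO, 90 °C) through a Meisenheimer complex stabilised by the para formyl group and comes back to the route at 13; the same fluoride serves steps 13 and 17.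

Second: step 20. The ester 29 has acidic α‑hydrogens and the diketo ester product is more acidic still, so proton transfer can consume the dianion before acylation is complete. The fallback avoids the dianion by using a masked acetoacetate monoanion and an acyl donor that cannot release a ketone during the reaction. It sets out from 29, which is converted with MeNH(OMe)·HCl and i‑PrMgCl (THF, −20 °C) into the heptamer Weinreb amide N-methoxy-N-methyl-2-(aryloxy)acetamide F4. The lithium dienolate of 2,2,6‑trimethyl‑4H‑1,3‑dioxin‑4‑one (LiHMDS, THF, −78 °C) is acylated by F4 to give the heptamer keto‑dioxinone 2,2-dimethyl-6-[3-(aryloxy)-2-oxopropyl]-4H-1,3-dioxin-4-one F5. Heating F5 in toluene with methanol (110 °C) expels acetone, and the acylketene is trapped as the methyl ester, coming back to the route at 32.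

Third: step 21. The C6 carbanion must out‑compete O‑acylation to the 4‑hydroxy‑2‑pyrone and retro‑Claisen cleavage, and this is the least precedented step. The fallback gives up the de novo ring and introduces ring A as an arene by the chemistry already proven six times. It sets out from 27, which is coupled with bromide 7 (CuI, picolinic acid, K3PO4, DMSO, 100 °C) to the A–H octamer aldehyde 3,5-bis(benzyloxy)-4-(aryloxy)benzaldehyde F6. Dakin oxidation (mCPBA, then K2CO3/MeOH) proceeds through the A–H octamer formate F7 to the A–H octamer phenol 3,5-bis(benzyloxy)-4-(aryloxy)phenol F8. Hydrogenolysis of its twenty benzyl ethers (H2, Pd(OH)2/C, THF/MeOH) comes back to the route at 34.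

Further compounds
F1 | step 9 | 2-[4-bromo-3,5-bis(benzyloxy)phenyl]-1,3-dioxolane | Brc1c(OCc2ccccc2)cc(C2OCCO2)cc1OCc1ccccc1
F2 | step 9 | 2-[4-fluoro-3,5-bis(benzyloxy)phenyl]-1,3-dioxolane | Fc1c(OCc2ccccc2)cc(C2OCCO2)cc1OCc1ccccc1
F3 | step 9 | 4-fluoro-3,5-bis(benzyloxy)benzaldehyde | O=Cc1cc(OCc2ccccc2)c(F)c(OCc2ccccc2)c1
F4 | step 20 | heptamer Weinreb amide: N-methoxy-N-methyl-2-(aryloxy)acetamide, aryloxy = 27 less its phenolic H | CON(C)C(=O)COc2cc(OCc9ccccc9)c(Oc3cc(OCc9ccccc9)c(OCc9ccccc9)c(OCc9ccccc9)c3Oc3cc(OCc9ccccc9)c(Oc4cc(OCc9ccccc9)c(OCc9ccccc9)c(OCc9ccccc9)c4Oc4cc(OCc9ccccc9)c(Oc5cc(OCc9ccccc9)c(OCc9ccccc9)c(OCc9ccccc9)c5Oc5cc(OCc9ccccc9)c(OCc9ccccc9)c(OCc9ccccc9)c5)c(OCc9ccccc9)c4)c(OCc9ccccc9)c3)c(OCc9ccccc9)c2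
F5 | step 20 | heptamer keto-dioxinone: 2,2-dimethyl-6-[3-(aryloxy)-2-oxopropyl]-4H-1,3-dioxin-4-one, aryloxy = 27 less its phenolic H | CC1(C)OC(=O)C=C(CC(=O)COc2cc(OCc9ccccc9)c(Oc3cc(OCc9ccccc9)c(OCc9ccccc9)c(OCc9ccccc9)c3Oc3cc(OCc9ccccc9)c(Oc4cc(OCc9ccccc9)c(OCc9ccccc9)c(OCc9ccccc9)c4Oc4cc(OCc9ccccc9)c(Oc5cc(OCc9ccccc9)c(OCc9ccccc9)c(OCc9ccccc9)c5Oc5cc(OCc9ccccc9)c(OCc9ccccc9)c(OCc9ccccc9)c5)c(OCc9ccccc9)c4)c(OCc9ccccc9)c3)c(OCc9ccccc9)c2)O1
F6 | step 21 | A–H octamer aldehyde: 3,5-bis(benzyloxy)-4-(aryloxy)benzaldehyde, aryloxy = 27 less its phenolic H | O=Cc1cc(OCc9ccccc9)c(Oc2cc(OCc9ccccc9)c(Oc3cc(OCc9ccccc9)c(OCc9ccccc9)c(OCc9ccccc9)c3Oc3cc(OCc9ccccc9)c(Oc4cc(OCc9ccccc9)c(OCc9ccccc9)c(OCc9ccccc9)c4Oc4cc(OCc9ccccc9)c(Oc5cc(OCc9ccccc9)c(OCc9ccccc9)c(OCc9ccccc9)c5Oc5cc(OCc9ccccc9)c(OCc9ccccc9)c(OCc9ccccc9)c5)c(OCc9ccccc9)c4)c(OCc9ccccc9)c3)c(OCc9ccccc9)c2)c(OCc9ccccc9)c1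
F7 | step 21 | A–H octamer formate: formate ester of F8 | O=COc1cc(OCc9ccccc9)c(Oc2cc(OCc9ccccc9)c(Oc3cc(OCc9ccccc9)c(OCc9ccccc9)c(OCc9ccccc9)c3Oc3cc(OCc9ccccc9)c(Oc4cc(OCc9ccccc9)c(OCc9ccccc9)c(OCc9ccccc9)c4Oc4cc(OCc9ccccc9)c(Oc5cc(OCc9ccccc9)c(OCc9ccccc9)c(OCc9ccccc9)c5Oc5cc(OCc9ccccc9)c(OCc9ccccc9)c(OCc9ccccc9)c5)c(OCc9ccccc9)c4)c(OCc9ccccc9)c3)c(OCc9ccccc9)c2)c(OCc9ccccc9)c1
F8 | step 21 | A–H octamer phenol: 3,5-bis(benzyloxy)-4-(aryloxy)phenol, aryloxy = 27 less its phenolic H | Oc1cc(OCc9ccccc9)c(Oc2cc(OCc9ccccc9)c(Oc3cc(OCc9ccccc9)c(OCc9ccccc9)c(OCc9ccccc9)c3Oc3cc(OCc9ccccc9)c(Oc4cc(OCc9ccccc9)c(OCc9ccccc9)c(OCc9ccccc9)c4Oc4cc(OCc9ccccc9)c(Oc5cc(OCc9ccccc9)c(OCc9ccccc9)c(OCc9ccccc9)c5Oc5cc(OCc9ccccc9)c(OCc9ccccc9)c(OCc9ccccc9)c5)c(OCc9ccccc9)c4)c(OCc9ccccc9)c3)c(OCc9ccccc9)c2)c(OCc9ccccc9)c1
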